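The north run and the north-west flask look nearly the same: equal partner in equal portions, equal precatalyst, but a different substrate charge, 0.019 M against 0.013 M. The percentages hide what they share, so we turn them into concentrations.

| flask | substrate | partner | precatalyst | remark | time |
|---|---|---|---|---|---|
| north-west | 0.013 M | 0.0195 M (in portions, 4) | 1.9 mM | the very flask that is asked about, followed so far; portions every 80 s |  |
| north | 0.019 M | 0.0195 M (in portions, 4) | 1.9 mM | run made earlier; portions every 80 s |  |
| flask | 0.013 M | 0.0195 M (in portions, 4) | 1.9 mM | the portions of partner follow each other after 80 s, the first at the start | 80 min |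

| run | time / min | target / % | substrate / % |
|---|---|---|---|
| north-west | 2.50 | 2 | 96 |
| north-west | 8.00 | 13 | 81 |
| north-west | 15.0 | 36 | 54 |
| north-west | 20.0 | 49 | 42 |
| north-west | 30.0 | 50 | 37 |
| north-west | 40.0 | 55 | 35 |
| north | 5.00 | 2 | 94 |
| north | 8.00 | 10 | 85 |
| north | 12.0 | 17 | 77 |
| north | 20.0 | 31 | 60 |
| north | 30.0 | 38 | 55 |
| north | 60.0 | 39 | 57 |

(readings scatter by 1.5 percentage points)



1. concentration of target at 80 min, in M
2. concentration of substrate at 80 min, in M

We call S, the stall amount, the concentration of substrate used up once the readings go flat. The north run is flat from 30.0 min to 60.0 min, so we average its two readings of substrate left: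

S = 0.019 M × (1 − mean of 55% and 57%) = 0.00836 M

The north-west flask at 40.0 min, from its smaller charge, has used 0.00845 M, the same within the scatter. Both runs go flat with substrate still in them, 57% in the north run and 35% in the north-west flask, and the two share their partner and precatalyst charges.

Our reckoning for the north-west flask at 80 min is therefore:

substrate = 0.013 M − S = 0.00464 M

target = 0.019 M × mean of 38% and 39% = 0.00732 M

The forecast gives 0.0074 M of target (0.0069 M to 0.0081 M) and 0.0045 M of substrate (0.0039 M to 0.005 M), with the ceiling “set by something common to both runs”. Our target lies slightly below its figure and our substrate slightly above.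

The flask gives 0.00692 M of target and 0.00458 M of substrate, both within tolerance of the forecast.

    target + free catalyst ⇌ isomer of the product + free catalyst, rate k1*[free catalyst]*[target] forward; the back reaction follows from the equilibrium constant (K = 0.340, k = 10.8 /M/s)
    substrate + free catalyst → catalyst intermediate A (k = 167 /M/s)
    partner + precatalyst → free catalyst + spent reagent (k = 0.133 /M/s)
    partner + catalyst intermediate A → catalyst intermediate B (k = 2.57 /M/s)
    partner → decomposed reagent (k = 0.00135 /s)
    catalyst intermediate B → free catalyst + target (k = 0.0129 /s)

At 80 min the partner, here the limiting reagent, stands at 0% of its charge, less than the substrate's 35%. We now use S on a neighbour charged with 0.033 M of substrate: subtracting S leaves 0.0246 M, and that neighbour holds 0.0246 M of substrate at 80 min.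

The numbers in the tables are calculated with made-up constants, and the scatter is random.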